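**Retrosynthetic overview**
1. 12 ⇐ 11 by hydrogenation of one alkene. No ring is built: the four benzene rings A–D are bought and joined in the order C+B, then D, then A.
2. 11 ⇐ styrene 6 + 1,4-benzoquinone 8 (ring A). Hydroboration followed by radical reductive alkylation of the quinone forms the ring A–CH2 bond and delivers the hydroquinone directly.
3. 6 ⇐ aldehyde 4 + phosphonate 5 (ring D) by Horner–Wadsworth–Emmons olefination.
4. 4 ⇐ key disconnection at the diaryl ether C–O bond (O3 of ring C to ring B). Unprotected 3,4-dihydroxybenzaldehyde 1 and 4-vinylphenylboronic acid 2 are joined by a boron-templated, copper-catalysed B-to-O aryl transfer.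

Assumption: the target SMILES contains no stereocentre and no double bond, so the compound is achiral and no enantiocontrol is needed. The only stereo-element in the route is the E alkene of 6, 9, 10 and 11, which step 4 removes.

**Step 1**
Reactants: 1 3,4-dihydroxybenzaldehyde; 2 (4-ethenylphenyl)boronic acid
Product: 4 3-(4-ethenylphenoxy)-4-hydroxybenzaldehyde, via aryl benzodioxaborole 3 (not isolated)
Conditions: 1, 2 (1.05 equiv), 4 Å MS, MeCN, rt, 1 h; then Cu(OAc)2 (20 mol %), pyridine (2 equiv), dry O2 (1 atm), rt, 24 h; aq. citric acid work-up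
Reagents that add atoms: none
Why: Proposed new method: condensing 1 with 2 stores both partners 1:1 in benzodioxaborole 3, which shields the catechol from oxidation by divalent copper and removes the acidity bias toward O4; acetate-triggered aryl transfer from boron to copper hands the catecholate over as a chelate, and in the square-planar trivalent copper aryl the aryl group sits trans to the weak donor O4 (para to CHO, a vinylogous carboxylate) and cis to the more electron-rich O3, so C–O reductive elimination arylates O3 and leaves the stabilised 4-phenoxide, which is too acidic and too hindered to couple again; the closest known reaction type is the Chan–Lam O-arylation of simple monophenols with arylboronic acids, which has not been shown on free catechols or as an aryl shift within an aryl catechol boronate.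

**Step 2**
Reactants: 4 3-(4-ethenylphenoxy)-4-hydroxybenzaldehyde; 5 diethyl (3-methoxybenzyl)phosphonate
Product: 6 2-(4-ethenylphenoxy)-4-[(E)-2-(3-methoxyphenyl)ethenyl]phenol
Conditions: 5 (1.3 equiv), KOtBu (2.6 equiv), DMF, 0 °C to 50 °C, 6 h; then 1 M HCl
Reagents that add atoms: none
Why: Horner–Wadsworth–Emmons olefination in which the extra base carries the phenol as its phenoxide, the strongly nucleophilic benzylic phosphonate anion still adds to the deactivated aldehyde on gentle warming, and elimination gives the E alkene, whose geometry is erased in step 4.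

**Step 3**
Reactants: 6 2-(4-ethenylphenoxy)-4-[(E)-2-(3-methoxyphenyl)ethenyl]phenol; 7 catecholborane; 8 1,4-benzoquinone
Product: 11 2-[2-(4-{2-hydroxy-5-[(E)-2-(3-methoxyphenyl)ethenyl]phenoxy}phenyl)ethyl]benzene-1,4-diol, via bis-boryl adduct 9 (not isolated), via O-boryl hydroquinone 10 (not isolated)
Conditions: 7 (2.1 equiv), Me2NC(O)Me (10 mol %), CH2Cl2, 40 °C, 4 h; then 8 (1.3 equiv), DMPU (1 equiv), trace air, 0 °C to rt, 2 h; H2O work-up
Reagents that add atoms: none
Why: Anti-Markovnikov hydroboration takes the terminal styrene far faster than the 1,2-diaryl alkene (the phenol is taken up as its borate), and the resulting B-alkylcatecholborane releases a primary alkyl radical that adds to carbon of benzoquinone in a chain carried by the aryloxyl radical attacking boron (reductive alkylation of quinones with organoboranes), so ring A arrives at the hydroquinone level with no protecting group.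

**Step 4**
Reactants: 11 2-[2-(4-{2-hydroxy-5-[(E)-2-(3-methoxyphenyl)ethenyl]phenoxy}phenyl)ethyl]benzene-1,4-diol
Product: 12 2-[2-(4-{2-hydroxy-5-[2-(3-methoxyphenyl)ethyl]phenoxy}phenyl)ethyl]benzene-1,4-diol (target)
Conditions: H2 (1 atm), 10% Pd/C, EtOAc/EtOH 1:1, rt, 4 h
Reagents that add atoms: none
Why: Heterogeneous catalytic hydrogenation saturates the only alkene while aryl ethers, the methyl ether and the phenols are inert, the reducing medium keeps ring A as the hydroquinone, and no stereocentre is created.

**Compound list**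
1 | 3,4-dihydroxybenzaldehyde | O=Cc1ccc(O)c(O)c1 | starting material
2 | (4-ethenylphenyl)boronic acid | C=Cc1ccc(cc1)B(O)O | starting material
3 | 2-(4-ethenylphenyl)-1,3,2-benzodioxaborole-5-carbaldehyde (not isolated) | O=Cc1ccc2OB(Oc2c1)c1ccc(C=C)cc1 | intermediate
4 | 3-(4-ethenylphenoxy)-4-hydroxybenzaldehyde | O=Cc1ccc(O)c(Oc2ccc(C=C)cc2)c1 | intermediate
5 | diethyl (3-methoxybenzyl)phosphonate | CCOP(=O)(Cc1cccc(OC)c1)OCC | starting material
6 | 2-(4-ethenylphenoxy)-4-[(E)-2-(3-methoxyphenyl)ethenyl]phenol | COc1cccc(/C=C/c2ccc(O)c(Oc3ccc(C=C)cc3)c2)c1 | intermediate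
7 | catecholborane (1,3,2-benzodioxaborole) | B1Oc2ccccc2O1 | starting material
8 | 1,4-benzoquinone | O=C1C=CC(=O)C=C1 | starting material
9 | B-alkylcatecholborane of 6, boron on the terminal carbon, ring C oxygen carried as its catechol borate, E alkene (not isolated) | COc1cccc(/C=C/c2ccc(OB3Oc4ccccc4O3)c(Oc3ccc(CCB4Oc5ccccc5O4)cc3)c2)c1 | intermediate
10 | ring A adduct with the hydroquinone oxygen meta to the chain and the ring C oxygen both carried as catechol borates, E alkene (not isolated) | COc1cccc(/C=C/c2ccc(OB3Oc4ccccc4O3)c(Oc3ccc(CCc4cc(OB5Oc6ccccc6O5)ccc4O)cc3)c2)c1 | intermediate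
11 | 2-[2-(4-{2-hydroxy-5-[(E)-2-(3-methoxyphenyl)ethenyl]phenoxy}phenyl)ethyl]benzene-1,4-diol | COc1cccc(/C=C/c2ccc(O)c(Oc3ccc(CCc4cc(O)ccc4O)cc3)c2)c1 | intermediate
12 | 2-[2-(4-{2-hydroxy-5-[2-(3-methoxyphenyl)ethyl]phenoxy}phenyl)ethyl]benzene-1,4-diol (achiral) | COc1cccc(CCc2ccc(O)c(Oc3ccc(CCc4cc(O)ccc4O)cc3)c2)c1 | target

**Step count**
Total step count: 4. Longest linear sequence: 4 (1 → 4 → 6 → 11 → 12). No protecting group is used.

**Three steps most likely to fail**

Step 1 (the proposed new step). The risks are arylation at O4 instead of O3, oxidation of the catechol by divalent copper and O2, and oxidative hydroxylation of 2. The fallback uses only known chemistry, sets out from 1 and comes back at 4. The more acidic 4-OH of 1 is alkylated selectively with allyl bromide (NaHCO3, NaI, DMF, 40 °C) to give 4-(allyloxy)-3-hydroxybenzaldehyde F1. Its single free phenol undergoes an ordinary Chan–Lam coupling with 2 (Cu(OAc)2 1 equiv, pyridine, 4 Å MS, CH2Cl2, air, rt) to give 4-(allyloxy)-3-(4-ethenylphenoxy)benzaldehyde F2. Deallylation by zerovalent palladium (Pd(PPh3)4 2 mol %, K2CO3, MeOH, rt) then returns 4.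

Step 2. The risk is that the para-phenoxide makes the aldehyde a poor electrophile and conversion stalls. The fallback masks the phenol, sets out from 4 and comes back at 6. Silylation (TBSCl, imidazole, DMF, rt) gives 4-[(tert-butyldimethylsilyl)oxy]-3-(4-ethenylphenoxy)benzaldehyde F3, which behaves as a normal aldehyde. Olefination with 5 (NaH, THF, 0 °C to rt) gives tert-butyl{2-(4-ethenylphenoxy)-4-[(E)-2-(3-methoxyphenyl)ethenyl]phenoxy}dimethylsilane F4. TBAF (THF, 0 °C) then frees 6.

Step 3. About one tenth of the hydroboration may give the branched isomer, whose benzylic radical transfers preferentially. The phenols may retard the radical chain, and the product may undergo redox exchange with excess quinone. The fallback replaces the radical alkylation by a cross-coupling, sets out from 6 and comes back at 12. Bromohydroquinone is benzylated (BnBr, K2CO3, acetone, reflux) to 1,4-bis(benzyloxy)-2-bromobenzene F5. A Heck reaction of F5 with the terminal vinyl group of 6 (Pd(OAc)2 5 mol %, P(o-tol)3, Et3N, DMF, 100 °C) gives 2-(4-{(E)-2-[2,5-bis(benzyloxy)phenyl]ethenyl}phenoxy)-4-[(E)-2-(3-methoxyphenyl)ethenyl]phenol F6. The conditions of step 4 then saturate both alkenes and cleave both benzyl ethers to give 12.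

**Further compounds**
F1 | step 1 | 4-(allyloxy)-3-hydroxybenzaldehyde | O=Cc1ccc(OCC=C)c(O)c1
F2 | step 1 | 4-(allyloxy)-3-(4-ethenylphenoxy)benzaldehyde | O=Cc1ccc(OCC=C)c(Oc2ccc(C=C)cc2)c1
F3 | step 2 | 4-[(tert-butyldimethylsilyl)oxy]-3-(4-ethenylphenoxy)benzaldehyde | O=Cc1ccc(O[Si](C)(C)C(C)(C)C)c(Oc2ccc(C=C)cc2)c1
F4 | step 2 | tert-butyl{2-(4-ethenylphenoxy)-4-[(E)-2-(3-methoxyphenyl)ethenyl]phenoxy}dimethylsilane | COc1cccc(/C=C/c2ccc(O[Si](C)(C)C(C)(C)C)c(Oc3ccc(C=C)cc3)c2)c1
F5 | step 3 | 1,4-bis(benzyloxy)-2-bromobenzene | Brc1cc(OCc2ccccc2)ccc1OCc1ccccc1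
F6 | step 3 | 2-(4-{(E)-2-[2,5-bis(benzyloxy)phenyl]ethenyl}phenoxy)-4-[(E)-2-(3-methoxyphenyl)ethenyl]phenol | COc1cccc(/C=C/c2ccc(O)c(Oc3ccc(/C=C/c4cc(OCc5ccccc5)ccc4OCc4ccccc4)cc3)c2)c1
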